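**Retrosynthetic overview**

1. The C5 side chain comes last (Mukaiyama hydration, Stille coupling, α-iodination). The C6–CH2 bond to the chroman comes from radical conjugate addition of a chroman-2-ylmethyl iodide to a bicyclic enone (hydrindenone numbering, C4 = carbonyl). The chroman (rings A/B) comes from an ortho-quinone methide hetero-Diels–Alder reaction followed by resolution.
2. Ring D (cyclopentane) is disconnected at C2–C3 and C1–C7a: a radical [3+2] annulation of a cyclohexenylmethyl iodide with phenyl vinyl sulfone as a removable ethylene equivalent.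
3. Enabling feature: the quaternary C3a carries an exocyclic CH2 (future C3, no β-hydrogen) and is bonded to the methyl-bearing alkene carbon C7a of ring C (C7a=C7). This homoallylic neopentyl iodide gives an adduct radical that can close only 5-exo on its own face, which forces the cis-fused, cis-dimethyl junction.
4. The quaternary C3a is set by an auxiliary-controlled Birch reduction–methylation of a 2-methoxy-6-methylbenzamide, so ring C derives from an arene.
5. Ring order: C (Birch), D (key step); B on arene A in a separate branch; then union and enone/side-chain adjustment.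

Key step: step 6

Assumption (step 2): the potassium enolate of the (R)-prolinol-ether amide is methylated on the face that gives the (1S) centre drawn for 6; if the sense is opposite, the (S)-auxiliary is used and nothing else changes.
Assumption (step 11): the (R)-acid gives the less soluble salt with one enantiomer of 1-phenylethylamine; a trial crystallisation settles the choice.

**Route**

Step 1
Reactants: 1 2-methoxy-6-methylbenzoic acid; 2 (R)-2-(methoxymethyl)pyrrolidine
Product: 4 (2-methoxy-6-methylphenyl)[(2R)-2-(methoxymethyl)pyrrolidin-1-yl]methanone, via acid chloride 3 (not isolated)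
Conditions: SOCl2, cat. DMF, CH2Cl2, 40 °C; then 2, Et3N, CH2Cl2, 0→23 °C
Reagents that add atoms: none
Why: Acyl chloride formation and amidation attach the prolinol-ether auxiliary that will control the quaternary centre; no stereocentre is formed.

Step 2
Reactants: 4 the benzamide
Product: 6 [(1S)-2-methoxy-1,6-dimethylcyclohexa-2,5-dien-1-yl][(2R)-2-(methoxymethyl)pyrrolidin-1-yl]methanone, via potassium amide enolate 5 (not isolated)
Conditions: K (2.3 equiv), NH3(l)/THF, t-BuOH (1.0 equiv), −78 °C; then MeI (3 equiv), −78 °C; NH4Cl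
Reagents that add atoms: iodomethane, CI
Why: Asymmetric Birch reduction–alkylation: the benzamide is reduced to a chelated potassium amide enolate of the 1,4-dihydroarene, and methylation on the face shielded least by the auxiliary should set the quaternary C1 as (S), leaving the methyl enol ether and the trisubstituted alkene in place.

Step 3
Reactants: 6 the dienyl amide
Product: 7 [(6S)-6,7-dimethyl-1,4-dioxaspiro[4.5]dec-7-en-6-yl][(2R)-2-(methoxymethyl)pyrrolidin-1-yl]methanone
Conditions: HOCH2CH2OH (5 equiv), PPTS (0.1 equiv), CH2Cl2, 23 °C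
Reagents that add atoms: ethylene glycol, OCCO
Why: Acid-catalysed transketalisation of the methyl enol ether masks the latent ketone as a dioxolane; the C7=C8 alkene cannot move into conjugation and no stereocentre is touched.

Step 4
Reactants: 7 the ketal amide
Product: 8 [(6R)-6,7-dimethyl-1,4-dioxaspiro[4.5]dec-7-en-6-yl]methanol
Conditions: LiH2NBH3 (4 equiv, from BH3·NH3 and LiN(i-Pr)2), THF, 0→66 °C; then 2 M NaOH
Reagents that add atoms: none
Why: Amide reduction: lithium amidotrihydroborate reduces hindered tertiary amides to primary alcohols with C–N cleavage and releases the auxiliary; the quaternary centre cannot epimerise (the descriptor changes by priority only).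

Step 5
Reactants: 8 the neopentyl alcohol
Product: 9 (6S)-6-(iodomethyl)-6,7-dimethyl-1,4-dioxaspiro[4.5]dec-7-ene
Conditions: I2 (1.5 equiv), PPh3 (1.5 equiv), imidazole (3 equiv), toluene, 85 °C
Reagents that add atoms: iodine, II
Why: Appel-type iodination through the alkoxyphosphonium salt should work on this neopentyl alcohol at elevated temperature because the carbon has no β-hydrogen to eliminate; the adjacent quaternary centre is untouched.

Step 6
Reactants: 9 the homoallylic neopentyl iodide; 10 phenyl vinyl sulfone
Product: 11 (3a'S,7a'S)-3a',7a'-dimethyl-1'-(phenylsulfonyl)octahydrospiro[1,3-dioxolane-2,4'-indene] (both C1' epimers)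
Conditions: 10 (6 equiv), Bu3SnH (1.5 equiv) and AIBN (0.2 equiv) added over 10 h, PhH (0.25 M in 9), 80 °C
Reagents that add atoms: none
Why: The tin radical abstracts iodine, the primary radical adds to the unsubstituted terminus of the vinyl sulfone (C2–C3 bond), the α-sulfonyl radical closes onto the methyl-bearing alkene carbon (C1–C7a bond) and the secondary C7 radical takes hydrogen from the stannane; the closest known reaction type is the radical [3+2] annulation of 3-butenyl (homoallyl) radicals with electron-poor alkenes. Ring D closes in the 5-exo-trig mode. The new quaternary C7a is controlled by the existing quaternary C3a, because the three-atom tether can reach only the alkene face on which it stands, so the ring fusion and the two methyl groups must be cis; the sulfonyl-bearing C1 forms as a mixture and is erased in step 7. The step needs intermolecular addition to beat direct reduction, 3-exo attack on the ring alkene (1,2-vinyl shift with ring expansion) and acyl migration; a high sulfone concentration, slow stannane addition, an unactivated ring alkene and the ketone masked as a dioxolane should secure this. It also needs 5-exo over 6-endo closure, which is favoured because attack at C7 would build a bridged bicyclo[3.3.1]nonane through a boat-like transition state.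

Step 7
Reactants: 11 the sulfonyl ketal
Product: 13 (3aS,7aS)-3a,7a-dimethyloctahydro-4H-inden-4-one, via desulfonylated ketal 12 (not isolated)
Conditions: Mg (20 equiv), MeOH, 50 °C; then 2 M HCl, THF, 23 °C
Reagents that add atoms: water, O
Why: Reductive desulfonylation by electron transfer from magnesium cleaves the C–S bond and erases the epimeric C1 centre, and aqueous acid then hydrolyses the dioxolane; the two quaternary centres are not affected.

Step 8
Reactants: 13 the hydrindanone
Product: 14 (3aS,7aS)-3a,7a-dimethyl-1,2,3,3a,7,7a-hexahydro-4H-inden-4-one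
Conditions: IBX (3 equiv), DMSO, 70 °C
Reagents that add atoms: none
Why: IBX dehydrogenation through the enol, which can form only towards C5 because C3a is quaternary, should give the conjugated enone; further dehydrogenation is blocked by the quaternary C7a.

Step 9
Reactants: 15 4-methoxy-2-methylphenol; 16 methyl methacrylate
Product: 18 methyl rac-6-methoxy-2,8-dimethylchromane-2-carboxylate, via ortho-quinone methide 17 (not isolated)
Conditions: (CH2O)n (1.5 equiv), 16 (5 equiv), Bu2NH (0.1 equiv), AcOH (0.5 equiv), 150 °C, sealed tube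
Reagents that add atoms: formaldehyde (as paraformaldehyde), C=O
Why: Condensation with formaldehyde at the only free ortho position gives an ortho-quinone methide that is trapped by the methacrylate in an inverse-electron-demand hetero-Diels–Alder reaction, with oxygen bonding to the substituted alkene carbon; the quaternary C2 is formed racemic.

Step 10
Reactants: 18 the racemic ester
Product: 19 rac-6-methoxy-2,8-dimethylchromane-2-carboxylic acid
Conditions: LiOH·H2O (3 equiv), THF/MeOH/H2O, 50 °C; then 1 M HCl
Reagents that add atoms: lithium hydroxide, [Li+].[OH-]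
Why: Saponification gives the acid needed for salt resolution; no stereocentre is changed.

Step 11
Reactants: 19 the racemic acid
Product: 20 (2R)-6-methoxy-2,8-dimethylchromane-2-carboxylic acid
Conditions: 1-phenylethylamine (1.0 equiv, whichever enantiomer gives the less soluble salt with 20), EtOAc/EtOH, two recrystallisations; then 1 M HCl, EtOAc
Reagents that add atoms: none
Why: Classical resolution by fractional crystallisation of the diastereomeric ammonium salts should deliver the (R)-acid, whose quaternary C2 cannot epimerise.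

Step 12
Reactants: 20 the (R)-acid
Product: 21 [(2R)-6-methoxy-2,8-dimethylchroman-2-yl]methanol
Conditions: BH3·THF (2.5 equiv), THF, 0→23 °C; then MeOH, H2O
Reagents that add atoms: none
Why: Borane reduction of a carboxylic acid via the acyloxyborane is chemoselective and leaves the aryl ethers and the stereocentre untouched.

Step 13
Reactants: 21 the chromanylmethanol
Product: 22 (2R)-2-(iodomethyl)-6-methoxy-2,8-dimethylchromane
Conditions: I2 (1.5 equiv), PPh3 (1.5 equiv), imidazole (3 equiv), toluene, 80 °C
Reagents that add atoms: iodine, II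
Why: Appel-type iodination of the neopentyl-type primary alcohol; the carbon has no β-hydrogen and the quaternary C2 is not involved.

Step 14
Reactants: 14 the bicyclic enone; 22 the chromanylmethyl iodide
Product: 23 (3aS,7aS)-6-{[(2R)-6-methoxy-2,8-dimethylchroman-2-yl]methyl}-3a,7a-dimethyloctahydro-4H-inden-4-one (C6 epimers)
Conditions: 22 (2.5 equiv), (Me3Si)3SiH (3 equiv, slow addition), Et3B (0.3 equiv)/air, toluene (1 M in 14), −20→0 °C
Reagents that add atoms: none
Why: Giese reaction: the silyl radical abstracts iodine, the nucleophilic primary radical adds to the enone β-carbon C6 and the α-keto radical is reduced by the silane; low temperature and high enone concentration are chosen so that addition outruns β-scission of the ring-B C–O bond, and the new C6 centre, formed unselectively, is erased in step 15.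

Step 15
Reactants: 23 the saturated ketone
Product: 25 (3aS,7aS)-6-{[(2R)-6-methoxy-2,8-dimethylchroman-2-yl]methyl}-3a,7a-dimethyl-1,2,3,3a,7,7a-hexahydro-4H-inden-4-one, via trimethylsilyl enol ether 24 (not isolated)
Conditions: TMSOTf (1.5 equiv), Et3N (3 equiv), CH2Cl2, 0 °C; then Pd(OAc)2 (1.1 equiv), MeCN, 23→40 °C
Reagents that add atoms: none
Why: Saegusa–Ito oxidation: the ketone can enolise only towards C5, and Pd(OAc)2 converts the silyl enol ether by β-hydride elimination of the C6 hydrogen into the β-substituted enone, removing the C6 stereocentre.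

Step 16
Reactants: 25 the β-substituted enone
Product: 26 (3aS,7aS)-5-iodo-6-{[(2R)-6-methoxy-2,8-dimethylchroman-2-yl]methyl}-3a,7a-dimethyl-1,2,3,3a,7,7a-hexahydro-4H-inden-4-one
Conditions: I2 (2.5 equiv), TMSN3 (2.5 equiv), pyridine/CH2Cl2 (1:1), 0→23 °C
Reagents that add atoms: iodine, II
Why: α-Iodination of an enone by conjugate addition of azide, iodination of the resulting silyl enol ether and elimination of hydrazoic acid is known for β-substituted cyclohexenones; without a strong iodonium source the electron-rich arene should be left alone.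

Step 17
Reactants: 26 the α-iodoenone
Product: 27 (3aS,7aS)-6-{[(2R)-6-methoxy-2,8-dimethylchroman-2-yl]methyl}-3a,7a-dimethyl-5-(2-methylprop-2-en-1-yl)-1,2,3,3a,7,7a-hexahydro-4H-inden-4-one
Conditions: tributyl(2-methylallyl)stannane (1.5 equiv), Pd2(dba)3 (5 mol %), AsPh3 (20 mol %), CuI (10 mol %), NMP, 23→45 °C
Reagents that add atoms: tributyl(2-methylallyl)stannane, CCCC[Sn](CCCC)(CCCC)CC(C)=C
Why: Stille coupling of the α-iodoenone forms the C5–CH2 bond under neutral conditions that cannot deprotonate the γ-CH2 next to ring B (which would open the chroman by elimination of the aryloxide).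

Step 18
Reactants: 27 the methallyl enone
Product: 28 (3aS,7aS)-5-(2-hydroxy-2-methylpropyl)-6-{[(2R)-6-methoxy-2,8-dimethylchroman-2-yl]methyl}-3a,7a-dimethyl-1,2,3,3a,7,7a-hexahydro-4H-inden-4-one (CNP0224132.1)
Conditions: Co(acac)2 (0.2 equiv), PhSiH3 (2.5 equiv), O2 (1 atm), THF, 23 °C; then aq. Na2S2O3
Reagents that add atoms: dioxygen, O=O
Why: Mukaiyama hydration: hydrogen-atom transfer from the cobalt hydride to the 1,1-disubstituted alkene gives the tertiary radical, which is trapped by O2 and reduced to the tertiary alcohol (Markovnikov); the tetrasubstituted, electron-poor enone alkene is too hindered to react.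

**Compound list**

1 | 2-methoxy-6-methylbenzoic acid | COc1cccc(C)c1C(=O)O | starting material
2 | (R)-2-(methoxymethyl)pyrrolidine | COC[C@H]1CCCN1 | starting material
3 | 2-methoxy-6-methylbenzoyl chloride | COc1cccc(C)c1C(Cl)=O | intermediate (not isolated)
4 | (2-methoxy-6-methylphenyl)[(2R)-2-(methoxymethyl)pyrrolidin-1-yl]methanone | COC[C@H]1CCCN1C(=O)c1c(C)cccc1OC | intermediate
5 | potassium amide enolate of the 1,4-dihydrobenzamide | [K+].[O-]C(N1CCC[C@@H]1COC)=C1C(C)=CCC=C1OC | intermediate (not isolated)
6 | [(1S)-2-methoxy-1,6-dimethylcyclohexa-2,5-dien-1-yl][(2R)-2-(methoxymethyl)pyrrolidin-1-yl]methanone | C[C@]1(C(=O)N2CCC[C@@H]2COC)C(C)=CCC=C1OC | intermediate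
7 | [(6S)-6,7-dimethyl-1,4-dioxaspiro[4.5]dec-7-en-6-yl][(2R)-2-(methoxymethyl)pyrrolidin-1-yl]methanone | C[C@]1(C(=O)N2CCC[C@@H]2COC)C(C)=CCCC12OCCO2 | intermediate
8 | [(6R)-6,7-dimethyl-1,4-dioxaspiro[4.5]dec-7-en-6-yl]methanol | C[C@]1(CO)C(C)=CCCC12OCCO2 | intermediate
9 | (6S)-6-(iodomethyl)-6,7-dimethyl-1,4-dioxaspiro[4.5]dec-7-ene | C[C@]1(CI)C(C)=CCCC12OCCO2 | intermediate
10 | phenyl vinyl sulfone | C=CS(=O)(=O)c1ccccc1 | starting material
11 | (3a'S,7a'S)-3a',7a'-dimethyl-1'-(phenylsulfonyl)octahydrospiro[1,3-dioxolane-2,4'-indene], C1' epimers | C12(OCCO1)[C@@]3(C)CCC(S(=O)(=O)c4ccccc4)[C@@]3(C)CCC2 | intermediate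
12 | (3a'S,7a'S)-3a',7a'-dimethyloctahydrospiro[1,3-dioxolane-2,4'-indene] | C12(OCCO1)[C@@]3(C)CCC[C@@]3(C)CCC2 | intermediate (not isolated)
13 | (3aS,7aS)-3a,7a-dimethyloctahydro-4H-inden-4-one | O=C1[C@@]2(C)CCC[C@@]2(C)CCC1 | intermediate
14 | (3aS,7aS)-3a,7a-dimethyl-1,2,3,3a,7,7a-hexahydro-4H-inden-4-one | O=C1[C@@]2(C)CCC[C@@]2(C)CC=C1 | intermediate
15 | 4-methoxy-2-methylphenol | COc1ccc(O)c(C)c1 | starting material
16 | methyl methacrylate | C=C(C)C(=O)OC | starting material
17 | 4-methoxy-2-methyl-6-methylidenecyclohexa-2,4-dien-1-one | C=C1C=C(OC)C=C(C)C1=O | intermediate (not isolated)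
18 | methyl rac-6-methoxy-2,8-dimethylchromane-2-carboxylate | COC(=O)C1(C)CCc2cc(OC)cc(C)c2O1 | intermediate
19 | rac-6-methoxy-2,8-dimethylchromane-2-carboxylic acid | OC(=O)C1(C)CCc2cc(OC)cc(C)c2O1 | intermediate
20 | (2R)-6-methoxy-2,8-dimethylchromane-2-carboxylic acid | COc1cc(C)c2c(c1)CC[C@](C)(C(=O)O)O2 | intermediate
21 | [(2R)-6-methoxy-2,8-dimethylchroman-2-yl]methanol | COc1cc(C)c2c(c1)CC[C@](C)(CO)O2 | intermediate
22 | (2R)-2-(iodomethyl)-6-methoxy-2,8-dimethylchromane | COc1cc(C)c2c(c1)CC[C@](C)(CI)O2 | intermediate
23 | (3aS,7aS)-6-{[(2R)-6-methoxy-2,8-dimethylchroman-2-yl]methyl}-3a,7a-dimethyloctahydro-4H-inden-4-one, C6 epimers | COc1cc(C)c2c(c1)CC[C@](C)(CC1CC(=O)[C@@]3(C)CCC[C@@]3(C)C1)O2 | intermediate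
24 | trimethylsilyl enol ether of 23 (C4=C5) | COc1cc(C)c2c(c1)CC[C@](C)(CC1C=C(O[Si](C)(C)C)[C@@]3(C)CCC[C@@]3(C)C1)O2 | intermediate (not isolated)
25 | (3aS,7aS)-6-{[(2R)-6-methoxy-2,8-dimethylchroman-2-yl]methyl}-3a,7a-dimethyl-1,2,3,3a,7,7a-hexahydro-4H-inden-4-one | COc1cc(C)c2c(c1)CC[C@](C)(CC1=CC(=O)[C@@]3(C)CCC[C@@]3(C)C1)O2 | intermediate
26 | (3aS,7aS)-5-iodo-6-{[(2R)-6-methoxy-2,8-dimethylchroman-2-yl]methyl}-3a,7a-dimethyl-1,2,3,3a,7,7a-hexahydro-4H-inden-4-one | COc1cc(C)c2c(c1)CC[C@](C)(CC1=C(I)C(=O)[C@@]3(C)CCC[C@@]3(C)C1)O2 | intermediate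
27 | (3aS,7aS)-6-{[(2R)-6-methoxy-2,8-dimethylchroman-2-yl]methyl}-3a,7a-dimethyl-5-(2-methylprop-2-en-1-yl)-1,2,3,3a,7,7a-hexahydro-4H-inden-4-one | COc1cc(C)c2c(c1)CC[C@](C)(CC1=C(CC(C)=C)C(=O)[C@@]3(C)CCC[C@@]3(C)C1)O2 | intermediate
28 | (3aS,7aS)-5-(2-hydroxy-2-methylpropyl)-6-{[(2R)-6-methoxy-2,8-dimethylchroman-2-yl]methyl}-3a,7a-dimethyl-1,2,3,3a,7,7a-hexahydro-4H-inden-4-one (CNP0224132.1) | COc1cc(C)c2c(c1)CC[C@](C)(CC1=C(CC(C)(C)O)C(=O)[C@@]3(C)CCC[C@@]3(C)C1)O2 | target

**Step count and risks**

Total: 18 steps. Longest linear sequence: 13 steps (steps 1–8 and 14–18); the chroman branch (steps 9–13) joins at step 14.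

Most likely to fail:

1. Step 6 (key step). The first radical may be reduced before it adds, may attack the ring alkene 3-exo and ring-expand, or the bulky α-sulfonyl radical may close 6-endo or telomerise. Fallback, from 8 back to 12: the two bonds would be made one after the other. Alcohol 8 would be oxidised (Dess–Martin periodinane) to (6R)-6,7-dimethyl-1,4-dioxaspiro[4.5]dec-7-ene-6-carbaldehyde F1. A Horner–Wadsworth–Emmons reaction (trimethyl phosphonoacetate, NaH) would give the E-enoate F2, and conjugate reduction (Mg, MeOH) the saturated ester F3. LiAlH4 would give the propanol F4, and I2/PPh3/imidazole the primary iodide F5. Bu3SnH/AIBN (PhH, 80 °C) would then close ring D by 5-exo-trig cyclisation of the unstabilised primary radical onto the methyl-bearing alkene carbon, giving ketal 12; the acid stage of step 7 leads on to 13.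

2. Step 14. The chroman-2-ylmethyl radical may undergo β-scission of the C2–O bond (opening of ring B to an aryloxyl radical) faster than it adds to the enone. Fallback, from 14 and 21 back to 23: no radical is placed on that carbon. Enone 14 would undergo copper-catalysed conjugate borylation (CuCl, NaOt-Bu, a bisphosphine, B2pin2, MeOH) to the β-boryl ketone F6, and NaIO4/NH4OAc would give the boronic acid F7. Alcohol 21 would be oxidised (Dess–Martin periodinane) to the carbaldehyde F8 and condensed with tosylhydrazide to the tosylhydrazone F9. Heating F7 and F9 with K2CO3 in dioxane (110 °C) should give 23 by metal-free reductive coupling of a tosylhydrazone with a boronic acid, through the diazo compound, boron-to-carbon shift and protodeboronation.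

3. Step 16. Conjugate addition at the hindered, fully substituted β-carbon may be too slow for complete α-iodination, or the electron-rich arene may be iodinated instead. Fallback, from 23 back to 27: the side chain is introduced before the double bond. The lithium enolate of 23 (LiN(i-Pr)2, THF, −78 °C; only C5 can be deprotonated) would be alkylated with 3-bromo-2-methylpropene to the 5-methallyl ketone F10. A second enolisation and PhSeBr would give the 5-phenylselanyl ketone F11. Oxidation (H2O2, pyridine) and syn-elimination of the selenoxide towards the ring C6 hydrogen should give 27; any exocyclic isomer would have to be separated.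

Further compounds
F1 | step 6 | (6R)-6,7-dimethyl-1,4-dioxaspiro[4.5]dec-7-ene-6-carbaldehyde | C[C@]1(C=O)C(C)=CCCC12OCCO2
F2 | step 6 | methyl (2E)-3-[(6S)-6,7-dimethyl-1,4-dioxaspiro[4.5]dec-7-en-6-yl]prop-2-enoate | C[C@]1(/C=C/C(=O)OC)C(C)=CCCC12OCCO2
F3 | step 6 | methyl 3-[(6S)-6,7-dimethyl-1,4-dioxaspiro[4.5]dec-7-en-6-yl]propanoate | C[C@]1(CCC(=O)OC)C(C)=CCCC12OCCO2
F4 | step 6 | 3-[(6S)-6,7-dimethyl-1,4-dioxaspiro[4.5]dec-7-en-6-yl]propan-1-ol | C[C@]1(CCCO)C(C)=CCCC12OCCO2
F5 | step 6 | (6S)-6-(3-iodopropyl)-6,7-dimethyl-1,4-dioxaspiro[4.5]dec-7-ene | C[C@]1(CCCI)C(C)=CCCC12OCCO2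
F6 | step 14 | (3aS,7aS)-3a,7a-dimethyl-6-(4,4,5,5-tetramethyl-1,3,2-dioxaborolan-2-yl)octahydro-4H-inden-4-one, C6 epimers | CC1(C)OB(OC1(C)C)C1CC(=O)[C@@]2(C)CCC[C@@]2(C)C1
F7 | step 14 | (3aS,7aS)-6-borono-3a,7a-dimethyloctahydro-4H-inden-4-one, C6 epimers | OB(O)C1CC(=O)[C@@]2(C)CCC[C@@]2(C)C1
F8 | step 14 | (2R)-6-methoxy-2,8-dimethylchromane-2-carbaldehyde | COc1cc(C)c2c(c1)CC[C@](C)(C=O)O2
F9 | step 14 | N'-{(E)-[(2R)-6-methoxy-2,8-dimethylchroman-2-yl]methylidene}-4-methylbenzenesulfonohydrazide | COc1cc(C)c2c(c1)CC[C@](C)(/C=N/NS(=O)(=O)c1ccc(C)cc1)O2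
F10 | step 16 | (3aS,7aS)-6-{[(2R)-6-methoxy-2,8-dimethylchroman-2-yl]methyl}-3a,7a-dimethyl-5-(2-methylprop-2-en-1-yl)octahydro-4H-inden-4-one | COc1cc(C)c2c(c1)CC[C@](C)(CC1C(CC(C)=C)C(=O)[C@@]3(C)CCC[C@@]3(C)C1)O2
F11 | step 16 | (3aS,7aS)-6-{[(2R)-6-methoxy-2,8-dimethylchroman-2-yl]methyl}-3a,7a-dimethyl-5-(2-methylprop-2-en-1-yl)-5-(phenylselanyl)octahydro-4H-inden-4-one | COc1cc(C)c2c(c1)CC[C@](C)(CC1C(CC(C)=C)([Se]c4ccccc4)C(=O)[C@@]3(C)CCC[C@@]3(C)C1)O2
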